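**Retrosynthetic overview**
1. Target 15 ⇐ removal of two aryl TBS groups from the bis-silyl arylidene lactone 14.
2. 14 ⇐ aldol condensation of (R)-β-(arylmethyl)-γ-butyrolactone 8 with aldehyde 10, which forms the exocyclic E-C=C bond.
3. 8 ⇐ enantioselective oxygen insertion (Baeyer–Villiger desymmetrisation) into prochiral cyclobutanone 6; this key step forms the ring C–O bond and sets the only stereocentre.
4. 6 ⇐ keteniminium [2+2] cycloaddition of O-TBS-eugenol 2 with N,N-dimethylacetamide 3.
5. Ring order: cyclobutanone first (step 2), then the γ-lactone by ring expansion (step 3); both arenes are bought.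

Assumption: the sense of induction of the new catalyst in step 3 cannot be predicted, so the catalyst antipode that gives (R)-8 is fixed in a first run by chiral HPLC and optical rotation.

**Step 1**
Reactants: 1 eugenol (4-allyl-2-methoxyphenol)
Product: 2 tert-butyl(4-allyl-2-methoxyphenoxy)dimethylsilane (O-TBS-eugenol)
Conditions: TBSCl (1.1 equiv), imidazole (2 equiv), DMF, 0 °C → rt
Reagents that add atoms: tert-butyldimethylsilyl chloride CC(C)(C)[Si](C)(C)Cl
Why: Imidazole-promoted O-silylation of the phenol (standard TBS protection), needed because Tf2O and LiHMDS in later steps would consume a free ArOH; no stereocentre is involved.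

**Step 2**
Reactants: 2 O-TBS-eugenol; 3 N,N-dimethylacetamide
Product: 6 3-[4-(tert-butyldimethylsilyloxy)-3-methoxybenzyl]cyclobutan-1-one, via keteniminium triflate 4 (not isolated), via cyclobutaniminium triflate 5 (not isolated)
Conditions: 3 (1.2 equiv), Tf2O (1.2 equiv), DCE, −15 °C; then 2, 2,4,6-collidine (1.2 equiv), reflux, 16 h; then aq. NaHCO3, rt
Reagents that add atoms: water O
Why: Ghosez keteniminium [2+2] cycloaddition, in which keteniminium 4 adds to the terminal alkene with the alkene CH2 bonding to the iminium carbon, so the arylmethyl group ends at C3, and hydrolysis of 5 releases the ketone; C3 is prochiral, so no stereocentre is formed yet.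

**Step 3**
Reactants: 6 3-[4-(tert-butyldimethylsilyloxy)-3-methoxybenzyl]cyclobutan-1-one
Product: 8 (R)-4-[4-(tert-butyldimethylsilyloxy)-3-methoxybenzyl]dihydrofuran-2(3H)-one, via Criegee adduct 7 (not isolated)
Conditions: C2-symmetric imidodiphosphoric acid built from two 3,3'-bis(2,4,6-triethylphenyl)-BINOL units (5 mol %, used as whichever enantiomer delivers (R)-8), 35% aq. H2O2 (1.5 equiv), CHCl3, −40 °C, 36 h
Reagents that add atoms: hydrogen peroxide OO
Why: Proposed new method: a confined chiral imidodiphosphoric acid should add H2O2 to the strained ketone and hold Criegee adduct 7 by two hydrogen bonds (P=O···H–O of the hemiketal, P–OH···O of the departing hydroxide) inside its C2-symmetric cleft; the 1,2-shift needs the migrating CH2–C bond antiperiplanar to the O–O bond and the arylmethyl tail can leave the cleft on one side only, so only one of the two enantiotopic ring CH2 groups migrates and C4 is set as R (Baeyer–Villiger desymmetrisation; the closest known reactions are the open BINOL-phosphoric-acid/H2O2 Baeyer–Villiger oxidation of 3-arylcyclobutanones, which is less selective for 3-benzyl groups, and imidodiphosphoric-acid/H2O2 sulfoxidation).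

**Step 4**
Reactants: 9 3-hydroxy-4,5-dimethoxybenzaldehyde
Product: 10 3-(tert-butyldimethylsilyloxy)-4,5-dimethoxybenzaldehyde
Conditions: TBSCl (1.1 equiv), imidazole (2 equiv), DMF, rt
Reagents that add atoms: tert-butyldimethylsilyl chloride CC(C)(C)[Si](C)(C)Cl
Why: Imidazole-promoted O-silylation (standard TBS protection) removes the acidic phenol before the enolate step; no stereocentre is involved.

**Step 5**
Reactants: 8 (R)-4-[4-(tert-butyldimethylsilyloxy)-3-methoxybenzyl]dihydrofuran-2(3H)-one; 10 3-(tert-butyldimethylsilyloxy)-4,5-dimethoxybenzaldehyde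
Product: 14 (3E,4R)-3-[3-(tert-butyldimethylsilyloxy)-4,5-dimethoxybenzylidene]-4-[4-(tert-butyldimethylsilyloxy)-3-methoxybenzyl]dihydrofuran-2(3H)-one, via lithium enolate 11 (not isolated), via lithium aldolate 12 (not isolated), via aldol acetate 13 (not isolated)
Conditions: LiHMDS (1.1 equiv), THF, −78 °C; 10 (1.1 equiv), −78 °C; Ac2O (1.3 equiv), −78 → 0 °C; DBU (3 equiv), rt
Reagents that add atoms: none
Why: One-pot aldol condensation, in which the lithium enolate adds to the non-enolisable aldehyde anti to the C4 substituent, the aldolate is acetylated and DBU eliminates acetate by E1cB to give the conjugated, thermodynamically preferred E-arylidene (aryl anti to C=O); C4 has no acidic hydrogen under these conditions and stays R.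

**Step 6**
Reactants: 14 (3E,4R)-bis-TBS arylidene lactone
Product: 15 (3E,4R)-3-(3-hydroxy-4,5-dimethoxybenzylidene)-4-(4-hydroxy-3-methoxybenzyl)dihydrofuran-2(3H)-one
Conditions: TBAF (2.2 equiv), AcOH (2.5 equiv), THF, 0 °C
Reagents that add atoms: none
Why: Fluoride desilylation of both aryl silyl ethers (Si–F bond formation), buffered with AcOH so the phenoxides are protonated at once and the lactone, the E-alkene and C4 are untouched.

**Compound list**
1 | eugenol (4-allyl-2-methoxyphenol) | C=CCc1ccc(O)c(OC)c1 | starting material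
2 | tert-butyl(4-allyl-2-methoxyphenoxy)dimethylsilane | C=CCc1ccc(O[Si](C)(C)C(C)(C)C)c(OC)c1 | intermediate
3 | N,N-dimethylacetamide | CC(=O)N(C)C | starting material
4 | N,N-dimethylketeniminium triflate | C=C=[N+](C)C.[O-]S(=O)(=O)C(F)(F)F | intermediate
5 | N-{3-[4-(tert-butyldimethylsilyloxy)-3-methoxybenzyl]cyclobutylidene}-N-methylmethanaminium triflate | C[N+](C)=C1CC(Cc2ccc(O[Si](C)(C)C(C)(C)C)c(OC)c2)C1.[O-]S(=O)(=O)C(F)(F)F | intermediate
6 | 3-[4-(tert-butyldimethylsilyloxy)-3-methoxybenzyl]cyclobutan-1-one (achiral, prochiral at C3) | O=C1CC(Cc2ccc(O[Si](C)(C)C(C)(C)C)c(OC)c2)C1 | intermediate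
7 | 1-hydroperoxy-3-[4-(tert-butyldimethylsilyloxy)-3-methoxybenzyl]cyclobutan-1-ol (Criegee adduct, catalyst-bound) | OOC1(O)CC(Cc2ccc(O[Si](C)(C)C(C)(C)C)c(OC)c2)C1 | intermediate
8 | (R)-4-[4-(tert-butyldimethylsilyloxy)-3-methoxybenzyl]dihydrofuran-2(3H)-one | COc1cc(C[C@H]2COC(=O)C2)ccc1O[Si](C)(C)C(C)(C)C | intermediate
9 | 3-hydroxy-4,5-dimethoxybenzaldehyde | COc1cc(C=O)cc(O)c1OC | starting material
10 | 3-(tert-butyldimethylsilyloxy)-4,5-dimethoxybenzaldehyde | COc1cc(C=O)cc(O[Si](C)(C)C(C)(C)C)c1OC | intermediate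
11 | lithium (R)-4-[4-(tert-butyldimethylsilyloxy)-3-methoxybenzyl]-4,5-dihydrofuran-2-olate (lithium enolate of 8) | COc1cc(C[C@H]2COC(O[Li])=C2)ccc1O[Si](C)(C)C(C)(C)C | intermediate
12 | lithium alkoxide of (3S,4R)-3-{[3-(tert-butyldimethylsilyloxy)-4,5-dimethoxyphenyl](hydroxy)methyl}-4-[4-(tert-butyldimethylsilyloxy)-3-methoxybenzyl]dihydrofuran-2(3H)-one (3,4-trans, both carbinol epimers) | COc1cc(C[C@H]2COC(=O)[C@@H]2C(O[Li])c2cc(OC)c(OC)c(O[Si](C)(C)C(C)(C)C)c2)ccc1O[Si](C)(C)C(C)(C)C | intermediate
13 | acetate of the (3S,4R)-aldol (3,4-trans, both carbinol epimers) | COc1cc(C[C@H]2COC(=O)[C@@H]2C(OC(C)=O)c2cc(OC)c(OC)c(O[Si](C)(C)C(C)(C)C)c2)ccc1O[Si](C)(C)C(C)(C)C | intermediate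
14 | (3E,4R)-3-[3-(tert-butyldimethylsilyloxy)-4,5-dimethoxybenzylidene]-4-[4-(tert-butyldimethylsilyloxy)-3-methoxybenzyl]dihydrofuran-2(3H)-one | COc1cc(C[C@H]2COC(=O)/C2=C/c2cc(O[Si](C)(C)C(C)(C)C)c(OC)c(OC)c2)ccc1O[Si](C)(C)C(C)(C)C | intermediate
15 | (3E,4R)-3-(3-hydroxy-4,5-dimethoxybenzylidene)-4-(4-hydroxy-3-methoxybenzyl)dihydrofuran-2(3H)-one | COc1cc(C[C@H]2COC(=O)/C2=C/c2cc(O)c(OC)c(OC)c2)ccc1O | target

**Step count and risks**
Total steps: 6. Longest linear sequence: 5 (steps 1, 2, 3, 5, 6); step 4 is a one-step side branch.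

Three steps most likely to fail:

Step 3 (the proposed new oxygen insertion; risk of low ee or slow turnover with the flexible arylmethyl group). The fallback uses known chemistry, sets out from 6 and returns at 8. Ketone 6 is deprotonated enantioselectively with lithium bis[(S)-1-phenylethyl]amide (or its antipode, whichever gives the R series) in THF at −100 °C with TMSCl present, giving the silyl enol ether (R)-tert-butyl{2-methoxy-4-[(3-trimethylsilyloxycyclobut-2-en-1-yl)methyl]phenoxy}dimethylsilane F1. Ozonolysis (O3, CH2Cl2/MeOH, −78 °C) with NaBH4 work-up gives (R)-4-hydroxy-3-[4-(tert-butyldimethylsilyloxy)-3-methoxybenzyl]butanoic acid F2, which closes to 8 on acidification.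

Step 2 (the electron-rich arene may be acylated by the keteniminium ion, or the aryl silyl ether may suffer at reflux). The fallback sets out from 2 and returns at 6. Dichloroketene, generated from trichloroacetyl chloride with Zn–Cu and POCl3 in Et2O, adds to 2 to give racemic 2,2-dichloro-3-[4-(tert-butyldimethylsilyloxy)-3-methoxybenzyl]cyclobutan-1-one F3. Reductive dechlorination with Zn dust in AcOH then gives 6.

Step 5 (one-pot aldol/acetylation/elimination; risks are incomplete elimination, E/Z mixtures and base-induced drift of the double bond into the ring). The fallback sets out from 8 and returns at 14. The enolate of 8 (LDA, THF, −78 °C) is trapped with diethyl chlorophosphate and further LDA induces the 1,3-phosphorus shift to give diethyl {(4S)-4-[4-(tert-butyldimethylsilyloxy)-3-methoxybenzyl]-2-oxotetrahydrofuran-3-yl}phosphonate F4 (C3 epimers). Horner–Wadsworth–Emmons olefination of F4 with 10 (NaH, THF, 0 °C → rt) gives 14 after separation of any Z-isomer.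

**Further compounds**
F1 | step 3 | (R)-tert-butyl{2-methoxy-4-[(3-trimethylsilyloxycyclobut-2-en-1-yl)methyl]phenoxy}dimethylsilane | COc1cc(C[C@H]2C=C(O[Si](C)(C)C)C2)ccc1O[Si](C)(C)C(C)(C)C
F2 | step 3 | (R)-4-hydroxy-3-[4-(tert-butyldimethylsilyloxy)-3-methoxybenzyl]butanoic acid | COc1cc(C[C@@H](CO)CC(=O)O)ccc1O[Si](C)(C)C(C)(C)C
F3 | step 2 | 2,2-dichloro-3-[4-(tert-butyldimethylsilyloxy)-3-methoxybenzyl]cyclobutan-1-one (racemic) | O=C1CC(Cc2ccc(O[Si](C)(C)C(C)(C)C)c(OC)c2)C1(Cl)Cl
F4 | step 5 | diethyl {(4S)-4-[4-(tert-butyldimethylsilyloxy)-3-methoxybenzyl]-2-oxotetrahydrofuran-3-yl}phosphonate (C3 epimers) | COc1cc(C[C@H]2COC(=O)C2P(=O)(OCC)OCC)ccc1O[Si](C)(C)C(C)(C)C
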